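## Retrosynthetic overview

1. Plakortolide F (23) ⇐ silyl ether 22 ⇐ radical removal of two temporary groups (C5–I and C2–O) from the iodolactone 19/20.
2. γ-Lactone (second ring) ⇐ 5-exo iodolactonisation of α-hydroxy acid 18 onto the C4=C5 bond of a 3,6-dihydro-1,2-dioxine; this sets C4 cis to C3.
3. 1,2-Dioxine (first ring) ⇐ [4+2] cycloaddition of singlet oxygen to the (3E,5E)-dienediol 15. C3 and C6 are set in one suprafacial event, and the face is dictated by the C2 carbinol, which comes from D-mannitol-derived glyceraldehyde acetonide 8 and is erased later.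
4. Diene 14 ⇐ Negishi coupling of the hydrozirconated propynyl-dioxolane 11 (from 8) with the (E)-vinyl iodide 7 (methylalumination of alkyne 5, itself from 1 + 2 + acetylide).

Assumption: locants C1–C15 in the "Why" lines follow plakortolide numbering (C1 lactone C=O, C2, C3 = CH–OO, C4 = C(Me)–O, C5, C6 = C(Me)–OO, C7–C15 chain); systematic names use von Baeyer numbering. Compounds 1, 2, 8 and all reagents are taken as catalogue chemicals.

## Route

Step 1
Reactants: 1 (4-bromophenoxy)triisopropylsilane; 2 1,9-dibromononane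
Product: 4 [4-(9-bromononyl)phenoxy]triisopropylsilane, via arylmagnesium bromide 3 (not isolated)
Conditions: 1, Mg, THF, reflux; then added to 2 (3 equiv), Li2CuCl4 (3 mol %), THF, −10 °C → rt
Reagents that add atoms: none
Why: Copper-catalysed (Kochi) sp2–sp3 Grignard cross-coupling, with excess dibromide enforcing mono-substitution; the aryl TIPS ether is inert and no stereocentre is involved.

Step 2
Reactants: 4 [4-(9-bromononyl)phenoxy]triisopropylsilane
Product: 5 triisopropyl[4-(undec-10-yn-1-yl)phenoxy]silane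
Conditions: HC≡CLi·H2NCH2CH2NH2 (1.5 equiv), DMSO, 15 °C → rt
Reagents that add atoms: lithium acetylide (ethylenediamine complex) [Li]C#C
Why: SN2 alkylation of acetylide by a primary bromide in a dipolar aprotic solvent; the hindered TIPS aryl ether survives.

Step 3
Reactants: 5 triisopropyl[4-(undec-10-yn-1-yl)phenoxy]silane
Product: 7 (E)-[4-(11-iodo-10-methylundec-10-en-1-yl)phenoxy]triisopropylsilane, via alkenylalane 6 (not isolated)
Conditions: AlMe3 (2.5 equiv), Cp2ZrCl2 (0.25 equiv), CH2Cl2, 0 °C → rt; then I2, THF, −30 → 0 °C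
Reagents that add atoms: trimethylaluminium C[Al](C)C; iodine II
Why: Negishi zirconium-catalysed methylalumination adds Me and Al syn across the terminal alkyne (Me on the internal carbon), and iodinolysis with retention gives the (E)-trisubstituted vinyl iodide that fixes the C5=C6 geometry.

Step 4
Reactants: 8 (R)-2,2-dimethyl-1,3-dioxolane-4-carbaldehyde
Product: 9 (S)-4-(2,2-dibromoethenyl)-2,2-dimethyl-1,3-dioxolane
Conditions: Zn, PPh3, CBr4 (2 equiv each), CH2Cl2, rt; then 8, 0 °C → rt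
Reagents that add atoms: carbon tetrabromide BrC(Br)(Br)Br
Why: Corey–Fuchs (Ramirez) dibromo-olefination with the acid-free Zn-generated ylide leaves the acetonide and the α-stereocentre untouched; the descriptor changes R → S only through CIP priorities.

Step 5
Reactants: 9 (S)-4-(2,2-dibromoethenyl)-2,2-dimethyl-1,3-dioxolane
Product: 11 (S)-2,2-dimethyl-4-(prop-1-yn-1-yl)-1,3-dioxolane, via lithium acetylide 10 (not isolated)
Conditions: n-BuLi (2.2 equiv), THF, −78 °C; then MeI, −78 °C → rt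
Reagents that add atoms: iodomethane CI
Why: Second stage of the Corey–Fuchs sequence (Br/Li exchange, Fritsch–Buttenberg–Wiechell shift, deprotonation) followed by C-methylation of the acetylide; the propargylic C–H is not touched at −78 °C, so the stereocentre is retained.

Step 6
Reactants: 11 (S)-2,2-dimethyl-4-(prop-1-yn-1-yl)-1,3-dioxolane; 7 (E)-[4-(11-iodo-10-methylundec-10-en-1-yl)phenoxy]triisopropylsilane
Product: 14 (S)-4-[(1E,3E)-2,4-dimethyl-13-{4-[(triisopropylsilyl)oxy]phenyl}trideca-1,3-dien-1-yl]-2,2-dimethyl-1,3-dioxolane, via alkenylzirconocene chloride 12 (not isolated), via alkenylzinc chloride 13 (not isolated)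
Conditions: 11 (1.5 equiv), Cp2Zr(H)Cl, THF, rt → 40 °C; ZnCl2, 0 °C; 7, Pd(PPh3)4 (5 mol %), rt
Reagents that add atoms: none
Why: Schwartz hydrozirconation adds H–Zr syn and, after equilibration, places Zr on the methyl-bearing carbon; Zr→Zn transmetalation and Negishi coupling then proceed with retention in both partners and give the (3E,5E)-diene.

Step 7
Reactants: 14 (S)-4-[(1E,3E)-2,4-dimethyl-13-{4-[(triisopropylsilyl)oxy]phenyl}trideca-1,3-dien-1-yl]-2,2-dimethyl-1,3-dioxolane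
Product: 15 (2S,3E,5E)-4,6-dimethyl-15-{4-[(triisopropylsilyl)oxy]phenyl}pentadeca-3,5-diene-1,2-diol
Conditions: AcOH/H2O/THF 3:1:1, 40 °C
Reagents that add atoms: none
Why: Mild acid-catalysed acetal hydrolysis goes through the tertiary oxocarbenium ion of the acetonide carbon, not the dienylic C2–O bond, so the diene geometry, C2 and the aryl TIPS ether are preserved.

Step 8
Reactants: 15 (2S,3E,5E)-4,6-dimethyl-15-{4-[(triisopropylsilyl)oxy]phenyl}pentadeca-3,5-diene-1,2-diol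
Product: 16 (1R)-1-[(3R,6R)-4,6-dimethyl-6-(9-{4-[(triisopropylsilyl)oxy]phenyl}nonyl)-3,6-dihydro-1,2-dioxin-3-yl]ethane-1,2-diol
Conditions: O2, TPP (1 mol %), hν (Na lamp), CH2Cl2, −30 °C
Reagents that add atoms: oxygen (reacts as singlet oxygen) O=O
Why: Hydroxy-directed [4+2] cycloaddition of singlet oxygen: the suprafacial addition to the (E,E)-diene places the C3 side chain and the C6 nonyl chain cis. Allylic 1,3-strain between C4–Me and C2 holds C2–H in the diene plane, so 1O2 enters on the face carrying the C2–OH (hydrogen bond, anti to the CH2OH arm; threo sense) and fixes C3 and C6 in the absolute sense of the target; the minor facial diastereomer is removed by chromatography here, while C2 still distinguishes it.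

Step 9
Reactants: 16 (1R)-1-[(3R,6R)-4,6-dimethyl-6-(9-{4-[(triisopropylsilyl)oxy]phenyl}nonyl)-3,6-dihydro-1,2-dioxin-3-yl]ethane-1,2-diol
Product: 18 (2S)-2-[(3R,6R)-4,6-dimethyl-6-(9-{4-[(triisopropylsilyl)oxy]phenyl}nonyl)-3,6-dihydro-1,2-dioxin-3-yl]-2-hydroxyacetic acid, via hydroxy aldehyde 17 (not isolated)
Conditions: TEMPO (10 mol %), NaOCl (5 mol %), NaClO2 (2 equiv), MeCN/pH 6.7 phosphate buffer, rt
Reagents that add atoms: sodium chlorite [Na+].[O-]Cl=O
Why: Oxoammonium (TEMPO) oxidation is selective for the primary alcohol and chlorite takes the aldehyde on to the acid (Zhao variant of the Anelli oxidation) at near-neutral pH, without glycol cleavage and without base that could trigger Kornblum–DeLaMare opening of the dioxine.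

Step 10
Reactants: 18 (2S)-2-[(3R,6R)-4,6-dimethyl-6-(9-{4-[(triisopropylsilyl)oxy]phenyl}nonyl)-3,6-dihydro-1,2-dioxin-3-yl]-2-hydroxyacetic acid
Product: 19 (1S,4R,5S,6R,9S)-9-hydroxy-5-iodo-4,6-dimethyl-4-(9-{4-[(triisopropylsilyl)oxy]phenyl}nonyl)-2,3,7-trioxabicyclo[4.3.0]nonan-8-one
Conditions: I2 (3 equiv), NaHCO3, MeCN, 0 °C, dark
Reagents that add atoms: iodine II
Why: Kinetic 5-exo iodolactonisation: the carboxylate opens the iodonium ion at the tertiary C4 in Markovnikov fashion, and because it is tethered through C3 it can only deliver oxygen to the face of C4 cis to the C3 side chain (cis-fused lactone, C4 set), with iodine anti at C5.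

Step 11
Reactants: 19 (1S,4R,5S,6R,9S)-9-hydroxy-5-iodo-4,6-dimethyl-4-(9-{4-[(triisopropylsilyl)oxy]phenyl}nonyl)-2,3,7-trioxabicyclo[4.3.0]nonan-8-one
Product: 20 O-[(1S,4R,5S,6R,9S)-5-iodo-4,6-dimethyl-8-oxo-4-(9-{4-[(triisopropylsilyl)oxy]phenyl}nonyl)-2,3,7-trioxabicyclo[4.3.0]nonan-9-yl] O-phenyl carbonothioate
Conditions: PhOC(S)Cl, pyridine, DMAP (cat.), CH2Cl2, 0 °C → rt
Reagents that add atoms: O-phenyl chlorothionoformate S=C(Cl)Oc1ccccc1
Why: Thioacylation of the secondary α-hydroxyl (Barton–McCombie activation) under weakly basic conditions that do not enolise the lactone, so the β-peroxide is not eliminated.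

Step 12
Reactants: 20 O-[(1S,4R,5S,6R,9S)-5-iodo-4,6-dimethyl-8-oxo-4-(9-{4-[(triisopropylsilyl)oxy]phenyl}nonyl)-2,3,7-trioxabicyclo[4.3.0]nonan-9-yl] O-phenyl carbonothioate
Product: 22 (1S,4R,6S)-4,6-dimethyl-4-(9-{4-[(triisopropylsilyl)oxy]phenyl}nonyl)-2,3,7-trioxabicyclo[4.3.0]nonan-8-one, via deiodinated thiocarbonate 21 (not isolated)
Conditions: Bu3SnH (4 equiv, ≥0.2 M), AIBN (cat.), PhH, 80 °C
Reagents that add atoms: none
Why: One radical chain performs the dehalogenation at C5 and the Barton–McCombie deoxygenation at C2; the high stannane concentration makes hydrogen transfer outrun attack of the C5 and C2 radicals on the O–O bond, and C3, C4 and C6 are not involved.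

Step 13
Reactants: 22 (1S,4R,6S)-4,6-dimethyl-4-(9-{4-[(triisopropylsilyl)oxy]phenyl}nonyl)-2,3,7-trioxabicyclo[4.3.0]nonan-8-one
Product: 23 plakortolide F, (1S,4R,6S)-4-[9-(4-hydroxyphenyl)nonyl]-4,6-dimethyl-2,3,7-trioxabicyclo[4.3.0]nonan-8-one
Conditions: TBAF, AcOH (1:1), THF, 0 °C
Reagents that add atoms: none
Why: Fluoride-induced cleavage of the aryl silyl ether, buffered with acetic acid so that neither the lactone nor the β-peroxy lactone unit is exposed to free base.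

## Compound list

1 | (4-bromophenoxy)triisopropylsilane | CC(C)[Si](Oc1ccc(Br)cc1)(C(C)C)C(C)C | starting material
2 | 1,9-dibromononane | BrCCCCCCCCCBr | starting material
3 | {4-[(triisopropylsilyl)oxy]phenyl}magnesium bromide (arylmagnesium bromide, formed in the flask) | CC(C)[Si](Oc1ccc([Mg]Br)cc1)(C(C)C)C(C)C | intermediate
4 | [4-(9-bromononyl)phenoxy]triisopropylsilane | CC(C)[Si](Oc1ccc(CCCCCCCCCBr)cc1)(C(C)C)C(C)C | intermediate
5 | triisopropyl[4-(undec-10-yn-1-yl)phenoxy]silane | CC(C)[Si](Oc1ccc(CCCCCCCCCC#C)cc1)(C(C)C)C(C)C | intermediate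
6 | (E)-dimethyl(2-methyl-11-{4-[(triisopropylsilyl)oxy]phenyl}undec-1-en-1-yl)alane (alkenylalane, formed in the flask) | CC(C)[Si](Oc1ccc(CCCCCCCCC/C(C)=C/[Al](C)C)cc1)(C(C)C)C(C)C | intermediate
7 | (E)-[4-(11-iodo-10-methylundec-10-en-1-yl)phenoxy]triisopropylsilane | CC(C)[Si](Oc1ccc(CCCCCCCCC/C(C)=C/I)cc1)(C(C)C)C(C)C | intermediate
8 | (R)-2,2-dimethyl-1,3-dioxolane-4-carbaldehyde (D-glyceraldehyde acetonide) | O=C[C@H]1COC(C)(C)O1 | starting material
9 | (S)-4-(2,2-dibromoethenyl)-2,2-dimethyl-1,3-dioxolane | BrC(Br)=C[C@H]1COC(C)(C)O1 | intermediate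
10 | lithium acetylide of (S)-4-ethynyl-2,2-dimethyl-1,3-dioxolane (formed in the flask) | [Li]C#C[C@H]1COC(C)(C)O1 | intermediate
11 | (S)-2,2-dimethyl-4-(prop-1-yn-1-yl)-1,3-dioxolane | CC#C[C@H]1COC(C)(C)O1 | intermediate
12 | chlorobis(cyclopentadienyl){(E)-1-[(4S)-2,2-dimethyl-1,3-dioxolan-4-yl]prop-1-en-2-yl}zirconium (alkenylzirconocene chloride, formed in the flask) | C/C(=C\[C@H]1COC(C)(C)O1)[Zr](Cl)(C2C=CC=C2)C3C=CC=C3 | intermediate
13 | chloro{(E)-1-[(4S)-2,2-dimethyl-1,3-dioxolan-4-yl]prop-1-en-2-yl}zinc (alkenylzinc chloride, formed in the flask) | C/C(=C\[C@H]1COC(C)(C)O1)[Zn]Cl | intermediate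
14 | (S)-4-[(1E,3E)-2,4-dimethyl-13-{4-[(triisopropylsilyl)oxy]phenyl}trideca-1,3-dien-1-yl]-2,2-dimethyl-1,3-dioxolane | CC(C)[Si](Oc1ccc(CCCCCCCCCC(\C)=C\C(\C)=C\[C@H]2COC(C)(C)O2)cc1)(C(C)C)C(C)C | intermediate
15 | (2S,3E,5E)-4,6-dimethyl-15-{4-[(triisopropylsilyl)oxy]phenyl}pentadeca-3,5-diene-1,2-diol | CC(C)[Si](Oc1ccc(CCCCCCCCCC(\C)=C\C(\C)=C\[C@H](O)CO)cc1)(C(C)C)C(C)C | intermediate
16 | (1R)-1-[(3R,6R)-4,6-dimethyl-6-(9-{4-[(triisopropylsilyl)oxy]phenyl}nonyl)-3,6-dihydro-1,2-dioxin-3-yl]ethane-1,2-diol | C[C@@]1(CCCCCCCCCc2ccc(O[Si](C(C)C)(C(C)C)C(C)C)cc2)C=C(C)[C@H]([C@H](O)CO)OO1 | intermediate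
17 | (2S)-2-[(3R,6R)-4,6-dimethyl-6-(9-{4-[(triisopropylsilyl)oxy]phenyl}nonyl)-3,6-dihydro-1,2-dioxin-3-yl]-2-hydroxyacetaldehyde (hydroxy aldehyde, formed in the flask) | C[C@@]1(CCCCCCCCCc2ccc(O[Si](C(C)C)(C(C)C)C(C)C)cc2)C=C(C)[C@H]([C@H](O)C=O)OO1 | intermediate
18 | (2S)-2-[(3R,6R)-4,6-dimethyl-6-(9-{4-[(triisopropylsilyl)oxy]phenyl}nonyl)-3,6-dihydro-1,2-dioxin-3-yl]-2-hydroxyacetic acid | C[C@@]1(CCCCCCCCCc2ccc(O[Si](C(C)C)(C(C)C)C(C)C)cc2)C=C(C)[C@H]([C@H](O)C(=O)O)OO1 | intermediate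
19 | (1S,4R,5S,6R,9S)-9-hydroxy-5-iodo-4,6-dimethyl-4-(9-{4-[(triisopropylsilyl)oxy]phenyl}nonyl)-2,3,7-trioxabicyclo[4.3.0]nonan-8-one | C[C@@]1(CCCCCCCCCc2ccc(O[Si](C(C)C)(C(C)C)C(C)C)cc2)[C@@H](I)[C@]2(C)OC(=O)[C@@H](O)[C@@H]2OO1 | intermediate
20 | O-[(1S,4R,5S,6R,9S)-5-iodo-4,6-dimethyl-8-oxo-4-(9-{4-[(triisopropylsilyl)oxy]phenyl}nonyl)-2,3,7-trioxabicyclo[4.3.0]nonan-9-yl] O-phenyl carbonothioate | C[C@@]1(CCCCCCCCCc2ccc(O[Si](C(C)C)(C(C)C)C(C)C)cc2)[C@@H](I)[C@]2(C)OC(=O)[C@@H](OC(=S)Oc3ccccc3)[C@@H]2OO1 | intermediate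
21 | O-[(1S,4R,6S,9S)-4,6-dimethyl-8-oxo-4-(9-{4-[(triisopropylsilyl)oxy]phenyl}nonyl)-2,3,7-trioxabicyclo[4.3.0]nonan-9-yl] O-phenyl carbonothioate (deiodinated thiocarbonate, formed in the flask) | C[C@@]1(CCCCCCCCCc2ccc(O[Si](C(C)C)(C(C)C)C(C)C)cc2)C[C@]2(C)OC(=O)[C@@H](OC(=S)Oc3ccccc3)[C@@H]2OO1 | intermediate
22 | (1S,4R,6S)-4,6-dimethyl-4-(9-{4-[(triisopropylsilyl)oxy]phenyl}nonyl)-2,3,7-trioxabicyclo[4.3.0]nonan-8-one | C[C@@]1(CCCCCCCCCc2ccc(O[Si](C(C)C)(C(C)C)C(C)C)cc2)C[C@]2(C)OC(=O)C[C@@H]2OO1 | intermediate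
23 | plakortolide F, (1S,4R,6S)-4-[9-(4-hydroxyphenyl)nonyl]-4,6-dimethyl-2,3,7-trioxabicyclo[4.3.0]nonan-8-one | C[C@@]1(CCCCCCCCCc2ccc(O)cc2)C[C@]2(C)OC(=O)C[C@@H]2OO1 | target

## Count and risks

Total steps: 13. Longest linear sequence: 11 (steps 1, 2, 3, 6, 7, 8, 9, 10, 11, 12, 13).

Most likely to fail:

Step 8 (photooxygenation). The trisubstituted diene termini carry allylic hydrogens, so ene hydroperoxidation (accelerated at C3=C4 by the free hydroxyl) can compete with the [4+2] mode, and the facial ratio rests on one hydrogen bond. The fallback sets out from 14 and comes back at 16. The acetonide 14 itself is photooxygenated (O2, TPP, hν, CH2Cl2, −78 °C). With no free hydroxyl the hydroxyl-assisted ene channel is closed, and the face is chosen sterically and stereoelectronically by the 1,3-strain-locked dioxolane (1O2 anti to its CH2O arm, the same sense as in step 8). This gives (4R)-4-[(3R,6R)-4,6-dimethyl-6-(9-{4-[(triisopropylsilyl)oxy]phenyl}nonyl)-3,6-dihydro-1,2-dioxin-3-yl]-2,2-dimethyl-1,3-dioxolane F1. AcOH/H2O at 40 °C then unmasks the diol 16, where the minor diastereomer is separated.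

Step 12 (double radical reduction). At 80 °C the C2 and C5 radicals sit β to the peroxide oxygens and may attack the O–O bond, and stannyl radicals slowly reduce peroxides. The fallback sets out from 19 and comes back at 22, replacing the thiocarbonyl chemistry by two C–I bonds that can be reduced at low temperature. Tf2O and 2,6-lutidine (CH2Cl2, −78 °C) convert 19 into (1S,4R,5S,6R,9S)-5-iodo-4,6-dimethyl-8-oxo-4-(9-{4-[(triisopropylsilyl)oxy]phenyl}nonyl)-2,3,7-trioxabicyclo[4.3.0]nonan-9-yl trifluoromethanesulfonate F2. Bu4NI (MeCN, 0 °C, SN2 with inversion) gives (1R,4R,5S,6R,9R)-5,9-diiodo-4,6-dimethyl-4-(9-{4-[(triisopropylsilyl)oxy]phenyl}nonyl)-2,3,7-trioxabicyclo[4.3.0]nonan-8-one F3. Bu3SnH with Et3B/air in toluene at −78 °C then removes both iodides, at a temperature where ring-opening of the peroxide cannot compete, to give 22.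

Step 6 (hydrozirconation/Negishi coupling). Incomplete regiocontrol of Zr–H addition next to the dioxolane, or sluggish transmetalation of the hindered alkenylzirconium, would give inseparable diene isomers. The fallback sets out from 11 (together with alkyne 5) and comes back at 14 with the polarity of the coupling reversed. Alkyne 11 is hydrozirconated and quenched with I2 to give the isolable (S,E)-4-(2-iodoprop-1-en-1-yl)-2,2-dimethyl-1,3-dioxolane F4, from which any regioisomer is removed by chromatography. Alkyne 5 is then methylaluminated as in step 3 to the alkenylalane 6, which is coupled in the same pot with F4 (ZnCl2 cat., Pd(PPh3)4, THF, rt) to give 14.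

## Further compounds

F1 | step 8 | (4R)-4-[(3R,6R)-4,6-dimethyl-6-(9-{4-[(triisopropylsilyl)oxy]phenyl}nonyl)-3,6-dihydro-1,2-dioxin-3-yl]-2,2-dimethyl-1,3-dioxolane | C[C@@]1(CCCCCCCCCc2ccc(O[Si](C(C)C)(C(C)C)C(C)C)cc2)C=C(C)[C@H]([C@H]2COC(C)(C)O2)OO1
F2 | step 12 | (1S,4R,5S,6R,9S)-5-iodo-4,6-dimethyl-8-oxo-4-(9-{4-[(triisopropylsilyl)oxy]phenyl}nonyl)-2,3,7-trioxabicyclo[4.3.0]nonan-9-yl trifluoromethanesulfonate | C[C@@]1(CCCCCCCCCc2ccc(O[Si](C(C)C)(C(C)C)C(C)C)cc2)[C@@H](I)[C@]2(C)OC(=O)[C@@H](OS(=O)(=O)C(F)(F)F)[C@@H]2OO1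
F3 | step 12 | (1R,4R,5S,6R,9R)-5,9-diiodo-4,6-dimethyl-4-(9-{4-[(triisopropylsilyl)oxy]phenyl}nonyl)-2,3,7-trioxabicyclo[4.3.0]nonan-8-one | C[C@@]1(CCCCCCCCCc2ccc(O[Si](C(C)C)(C(C)C)C(C)C)cc2)[C@@H](I)[C@]2(C)OC(=O)[C@H](I)[C@@H]2OO1
F4 | step 6 | (S,E)-4-(2-iodoprop-1-en-1-yl)-2,2-dimethyl-1,3-dioxolane | C/C(I)=C\[C@H]1COC(C)(C)O1
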